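All constants come from no measurement; the result is computed.

At early times the enzyme and the protic impurity both pull on the starting material, and we want to know how much of it stands as isomer of the product at the end.

    starting material + enzyme ⇌ complex A (K1 = 18.2 M⁻¹, k1 = 49100 M⁻¹ h⁻¹)
    complex A → enzyme + target (k2 = 349 h⁻¹)
    second substrate + enzyme ⇌ complex B (K3 = 11.4 M⁻¹, k3 = 76800 M⁻¹ h⁻¹)
    complex B → enzyme + second product (k4 = 161 h⁻¹)
    target + enzyme ⇌ isomer of the product + enzyme, rate k5*[enzyme]*[target] forward; the back reaction follows from the equilibrium constant (K5 = 0.138, k5 = 2210 M⁻¹ h⁻¹)
    starting material + protic impurity → quenched substrate (k6 = 10.1 M⁻¹ h⁻¹)

common to all: protic impurity 0.0200 M; enzyme 50 µM; time 25 h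
- south: starting material 0.10 M; second substrate 0.100 M (fed, over 10 h); all else is in the flask from the start; the feed brings no volume worth counting
- west: starting material 0.10 M; second substrate 0.100 M (in portions, 2, over 10 h); first portion at the start, last at 10 h
- north-east: starting material 0.10 M; second substrate 0.100 M; everything together at the start
- north-west: starting material 0.10 M (fed, over 10 h); second substrate 0.100 M; all else is in the flask from the start; the feed brings no volume worth counting

- the flask that comes out highest in amount of isomer of the product, in percent of the starting material charged, or "all alike" when all lie within 1.5 percentage points (south / west / north-east / north-west / all alike)
- isomer of the product at the end, in percent of the starting material charged, south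
- isomer of the product at the end, in percent of the starting material charged, west
- isomer of the product at the end, in percent of the starting material charged, north-east
- isomer of the product at the end, in percent of the starting material charged, north-west

1. Take the first extreme, where the enzyme wins every molecule and step 5 reaches its equilibrium. Isomer is then 12.1% of the charge.

2. Take the second extreme, where the impurity first takes its whole charge, one starting material each. The pool shrinks by the ratio of impurity charge to starting-material charge. We call the equilibrium share of that smaller pool the isomer ceiling, and it is 9.70% of the charge. Dosing does not enter it.

3. Now the enzyme's clock. Falling back plus going on, over forming, gives Michaelis constants of 0.0621 M for starting material and 0.0898 M for second substrate. At low [starting material] the decay is pseudo-first-order, with time constant 7.52 h if [second substrate] stays at its full charge. That overstates the competition, while the saturation we left out errs the other way.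

4. Which extreme is nearer? Against starting material at its full charge, the impurity has a time constant of 0.990 h, shorter than the enzyme's clock, so we commit to the second. Step 5 relaxes in 1.10 h with the whole enzyme charge free, far shorter than the run.

5. Compute the correction alone: the ceiling times the unconverted fraction, exp(−time/clock). With starting material present from the start, we get south 9.35%, west 9.35% and north-east 9.35%. North-west gets its clock from the end of the feed, which gives 8.38%. North-west's correction, 1.3 percentage points, stays under the margin, so we say all alike.

The forecast gives 9.4%, 9.4%, 9.3% and 8.9% for south, west, north-east and north-west, answers all alike (“All flasks come out alike, at about 9% isomer”), and stands above our north-west.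

The simulation gives 9.35%, 9.36%, 9.27% and 8.86% in that order, so the answer is all alike.

North-west ends 0.84 points under the ceiling with 4.81% of its starting material left, after 2.00 clocks from the end of its feed, and left ten times as long it reads 9.71%, level with the ceiling. The neighbour north-west flask with 2.0 × 10⁻⁵ M of enzyme has the same ceiling but a clock of 18.8 h, so the same interval is 0.798 clocks, and it holds 34.9% starting material and reads 3.89%.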